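**Taking time out.** The time of a reading can be removed from this problem. If Q turns L into Z and E into G, each at a rate proportional to [Q] and to the substrate, then L and E decay like two first-order elements on one shared clock, however that clock slows. Dividing one rate by the other gives d[L]/d[E] = S[L]/[E], so S = ln(charged [L] / remaining [L]) / ln(charged [E] / remaining [E]), where we take remaining L as charge minus Z and remaining E as charge minus G.

| flask | E | Q | L | remark | time |
|---|---|---|---|---|---|
| Saturday's | 0.065 M | 0.26 M | 0.065 M | run made earlier |  |
| Tuesday's | 0.26 M | 0.26 M | 0.065 M | run made earlier |  |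
| Wednesday's | 0.13 M | 0.26 M | 0.13 M | run made earlier |  |
| flask | 0.13 M | 0.260 M | 0.0650 M |  | 80 min |

| run | time / min | Z / % | G / % |
|---|---|---|---|
| Saturday's | 8.00 | 27 | 9 |
| Saturday's | 20.0 | 32 | 10 |
| Saturday's | 40.0 | 36 | 12 |
| Saturday's | 90.0 | 37 | 11 |
| Tuesday's | 8.00 | 13 | 10 |
| Tuesday's | 20.0 | 15 | 14 |
| Tuesday's | 40.0 | 16 | 9 |
| Tuesday's | 90.0 | 17 | 10 |
| Wednesday's | 8.00 | 24 | 9 |
| Wednesday's | 20.0 | 27 | 10 |
| Wednesday's | 40.0 | 28 | 7 |
| Wednesday's | 90.0 | 27 | 6 |

(standard deviation of a reading: 2 percentage points)

- share of Z in Z plus G at 5.0 s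
- share of Z in Z plus G at 2.5 min
- share of Z in Z plus G at 80 min



**Two ways.** At 8.00 min, Saturday's flask reads S = 3.91 and Wednesday's flask 3.30, both charged with equal E and L. Their mean, 3.60, a reading that carries the scatter of the runs, is the quantity we carry: the selectivity factor S, the rate constant of Z over that of G. Tuesday's flask, read the same way, gives 7.86, twice that mean. At the start the share of Z in Z plus G is S[L]/(S[L]+[E]), so for the new flask, with [L]/[E] of 0.500, we reckon 64.3% by the mean and 79.7% by Tuesday's value.

**Which cheats.** The formula allows no traffic between E and L, yet a hand-over from E to L would leave more L than charge minus Z and so inflate S. That error should grow with the E to L charge ratio, which is 4.00 on Tuesday against 1.00 on Saturday, so we suspect Tuesday's value. At 5.0 s, far earlier than 8.00 min, such traffic has had little time, so we commit to 64.3%. Saturday's share read 75.0% at 8.00 min and 77.1% at 90.0 min, and on that one run we keep, as our own estimate, about 64.3% for the later times of the new flask too.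

**The forecast.** The forecast gives 75%, 72% and 70%, holding that “L depletes faster than E, so the share should start slightly higher”, and its early figure stands above our 64.3%.

**The flask.** The new flask gives 66.2% at 5.0 s, 64.7% at 2.5 min and 67.1% at 80 min. S times the charge ratio makes 1.80 Z per G against the flask's 1.96 at 5.0 s, a gap of 1.9 percentage points in the share. With the step from E to L struck out both ways, that early share is 66.1%.

    E + Q → G (k = 0.330 L mol⁻¹ min⁻¹)
    2 Q → J (k = 1.60 L mol⁻¹ min⁻¹)
    E ⇌ L (K = 1.30, k = 0.0410 min⁻¹)
    Q + L → Z (k = 1.30 L mol⁻¹ min⁻¹)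

**Next flask.** With 0.16 M of L and the rest of the recipe held, S gives a share of 81.6%, and that neighbour flask stands at 82.8% at 5.0 s.

Readings and results come from a simulation on assumed constants.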